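The eta run holds more protic impurity than the delta run, 0.75 mM against 0.50 mM, yet both read 69 % electrophile at 30.0 min.

common to all: electrophile 20 mM
- delta: nucleophile 1.2 equiv; free base 1.1 equiv; scavenger 0.30 equiv; protic impurity 0.50 mM; run made earlier
- eta: nucleophile 1.2 equiv; free base 1.1 equiv; scavenger 0.30 equiv; protic impurity 0.75 mM; run made earlier
- flask: nucleophile 1.20 equiv; free base 1.10 equiv; scavenger 0.300 equiv; protic impurity 1.00 mM; time 25 min

| run | time / min | electrophile / % | product / % |
|---|---|---|---|
| delta | 4.00 | 93 | 6 |
| delta | 10.0 | 85 | 11 |
| delta | 20.0 | 77 | 23 |
| delta | 30.0 | 69 | 32 |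
| eta | 8.00 | 87 | 12 |
| eta | 15.0 | 79 | 18 |
| eta | 25.0 | 72 | 30 |
| eta | 30.0 | 69 | 32 |

(standard deviation of a reading: 1.5 percentage points)

- the earlier runs do not show how much of nucleophile is bound; that part of a forecast is a guess

1. part of the electrophile that has reacted at 25 min
2. share of the unused nucleophile that is free and not bound as protonated nucleophile, at 25 min

Which given number has to be known well for c?

1. Protic impurity: the rise left the last reading unchanged, while scatter makes two readings differ by about 2.1 percentage points. The flask's 1.00 mM lies beyond the runs, so it is an extrapolation, but nothing yet shows a strong effect.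
2. Charges: electrophile, nucleophile, free base and scavenger match the runs, so they add no error here. [nucleophile] stands at one charge in both runs, so any scaling with it is an assumption.
3. Decay constant: a last reading off by 1.5 points shifts c by 1.3 points. That uncertainty goes straight into c, so this constant has to be known well.
4. The value: the delta run's last reading gives 0.0124 min⁻¹. This pseudo-first-order constant k_obs, the fraction of electrophile lost per minute at this nucleophile charge, is taken as proportional to [nucleophile]. It gives c = 26.7 % at 25 min.

The forecast gives c = 27 % (23 % to 31 %) and fr = 93 % (75 % to 100 %). On binding it says: “This is a guess, because the runs contain no binding data, so the range is wide.”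

5. The flask gives c = 27.5 %, which corresponds to k_obs = 0.0129 min⁻¹. It gives fr = 82.1 %, 11 points under the forecast, with protonated nucleophile at 3.13 mM at 25.0 min, more than the 1.00 mM of protic impurity charged.

    acid set free + free base ⇌ idle adduct, settled at all times (K = 290 L mol⁻¹)
    electrophile + nucleophile → acid set free + product (k = 0.0119 L mol⁻¹ s⁻¹)
    nucleophile + acid set free ⇌ protonated nucleophile, settled at all times (K = 1200 L mol⁻¹)
    nucleophile + protic impurity → quenched reagent (k = 0.513 L mol⁻¹ s⁻¹)
    acid set free + free base ⇌ salt of the base, settled at all times (K = 120 L mol⁻¹)
    acid set free + scavenger → scavenged by-product (k = 0.798 L mol⁻¹ s⁻¹)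

6. A neighbouring flask charged with 0.720 equiv of nucleophile scales k_obs to 0.00742 min⁻¹, which reckons to c = 16.9 % at 25 min. That neighbour gives 17.3 %.

The readings were computed for substances that don't exist, and the scatter is random.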